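## Structural features

Curlignan (15) is a 2,3-dihydro-1-benzofuran in which benzo ring A is fused through C3a and C7a to the five-membered O1–C2–C3 ring. Ring A carries a methyl ester at C5 (para to O1) and a methoxy group at C7 (ortho to O1); C2 carries ring B (4-hydroxy-3-methoxyphenyl) and C3 a hydroxymethyl group. C2 (S) and C3 (R) are adjacent stereocentres with the aryl and hydroxymethyl groups trans. The C2–O1 bond is the fragile point: it is a benzylic aryl ether para to the ring B phenol, so a free phenolate can expel O1 as a quinone methide, acid can ionise it and hydrogenolysis can cleave it. Any intermediate with a carbonyl group on C3 is epimerisable at C3 and can open by beta-elimination of O1, which helps in setting trans but is dangerous under strong base. The C5 ester and the C3 carbon end at different oxidation levels, so they should not both be esters when the hydride is applied. The real difficulty is absolute control of C2, with the relative configuration at C3, on a ring that offers no directing group. The key step uses the fact that C2–H is a benzylic ether C–H bond 1,5-related to C3 through O1, C7a and C3a, so a carbene at C3 can insert into it and close the C2–C3 bond and the dihydrofuran ring in one event.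

## Logic of the disconnections

**15 from 14.** Only the O–Si bond of the ring B phenol is cut. The phenol stays masked to the end because, once free, it makes the C2–O1 bond base-labile. The forward step must be a desilylation that never leaves a free phenolate standing. A triisopropylsilyl group is preferred to a smaller silyl group because it has to survive a Grignard reagent, amine bases and hot basic methanol.

**14 from 13.** The C5–carbonyl bond is cut, tracing the ester to an aryl bromide. Bromine is inert to the carbene, to base and to borohydride, and its late conversion avoids having to tell two esters apart in the reduction. The forward step is a palladium-catalysed methoxycarbonylation that must tolerate a free primary alcohol and an aryl silyl ether.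

**13 from 12, and 12 from 11.** No skeletal bond is cut: the C3 hydroxymethyl group goes back to a methyl ester and the trans ester to its cis epimer. The ester is what makes C3 a carbene carbon earlier and what makes C3 correctable afterwards. The forward demands are a base mild enough to epimerise without opening the ring and a hydride that spares the aryl bromide.

**11 from 10.** The C2–C3 bond is cut, which opens the dihydrofuran ring and removes both stereocentres. What remains is an achiral aryl benzyl ether with a diazo ester on ring A. The forward step must select one of the two enantiotopic OCH2 hydrogens under catalyst control.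

**10 from 8 (through 9), and 8 from 6 (through 7).** The diazo group is traced to a ketone, and then the aryl–carbonyl bond is cut. Both carbons of the future C3 unit therefore come in one operation from dimethyl oxalate and an arylmagnesium species. This replaces a multistep one-carbon homologation of an aryl aldehyde and avoids sulfonyl azides. The demand is an iodine–magnesium exchange that leaves the aryl bromide and the benzylic ether alone.

**6 from 5 and 3.** The O–CH2 bond of the aryl benzyl ether is cut. Joining a phenol and a benzylic alcohol directly avoids a 4-silyloxybenzyl halide, which ionises readily, and avoids carbonate in a dipolar solvent, which strips aryl silyl ethers. The demand is a Mitsunobu reaction on a phenol flanked by two ortho substituents.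

**5 from 4, and 3 from 2 from 1.** The C–I bond ortho to the phenol is cut, leaving a cheap bromophenol. Ring B goes back by functional group changes to a commodity aldehyde. The demands are ortho-selective iodination and a borohydride reduction that leaves the aryl silyl ether intact.

## Other disconnections considered

**Alternative 1:** Ring A is built last by cutting C3a–C7a and C6–C7. The forward step is the isomerisation of the furan ethynyl ether A1 with Ph3PAuNTf2, a cationic monovalent gold complex. The furan carbon bearing the side chain attacks the oxygen-bearing alkyne carbon, the other furan alpha-carbon ends bonded to the terminal alkyne carbon, and the furan oxygen emerges as the C7 phenol of A2.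
- In its favour: ring A and the dihydrofuran ring close together in an atom-economic step. The C5 ester and the C7 oxygen are placed without ambiguity, and no C3 carbonyl ever exists, so there is no epimerisation or ring-opening risk at that stage. On regiochemistry of ring A and on avoiding carbon monoxide it is the better plan.
- Against it here: the key step creates no stereocentre, so the anti C2/C3 pair of A1 must be made beforehand by a separate enantioselective acyclic sequence. The ethynyl ether must be installed on a secondary, electron-rich benzylic oxygen and is prone to ionisation or ketene-forming fragmentation under Lewis acids. The ester-bearing furan is a weakened nucleophile. After A2 an O-methylation and two deprotections remain.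
- Comparison: the chosen plan sets both stereocentres catalytically in the ring-forming step from an achiral precursor and should be several steps shorter. It pays for this with a late carbonylation.

**Alternative 2:** The O1–C2 bond is cut. In the forward step Ag2O oxidises the 4-hydroxy-3-methoxybenzyl unit of the diarylpropanol A3 to the para-quinone methide A4. The ring A phenol then adds to the methide carbon in a 5-exo closure, giving A5 with ring B trans to the C3 substituent.
- In its favour: ring B needs no protecting group, ring A already has its final substitution, and A5 is one desilylation from 15. No diazo compound, carbene or carbon monoxide is involved. On protecting-group economy and endgame length it is the better plan, and on trans selectivity it is probably the equal, since trans is also the thermodynamic outcome.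
- Against it here: all absolute stereochemistry rests on the single C3 centre of A3, which needs its own asymmetric synthesis, most plausibly a stoichiometric auxiliary alkylation. A4 has a hydrogen on C3 next to the methide, so tautomerisation to a styrene would erase that centre. The oxidant must discriminate between two phenols, and C2 is set only by substrate control.
- Comparison: the overall step count should be similar. The chosen plan controls C2 directly with a catalyst and corrects C3 afterwards, whereas here C2 is relayed from a centre that is itself at risk in the key intermediate.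

**Alternative 3:** Ring A is built by cutting C3a–C4 and C7–C7a. The forward step is an inverse-demand [4+2] cycloaddition of the bromopyrone A6 with the cyclic silyl ketene acetal A7. Pyrone C6 bonds to the nucleophilic ketene acetal carbon and pyrone C3 to the acetal carbon. Loss of CO2 and trimethylsilanol then aromatises ring A to give A8 with the trans dihydrofuran ring intact.
- In its favour: the plan is convergent, the polarity match fixes the regiochemistry, and the C5 ester is present from the start, which is better than a late carbonylation. The trans stereodiad sits in a ring where it is thermodynamically comfortable.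
- Against it here: C7 arrives as a bromide and needs a late C–O coupling to become the methoxy group, so the late aryl halide step is a tie and not a gain. Aromatisation must expel trimethylsilanol and not the ring oxygen from the acetal-like C7a; the wrong choice opens the dihydrofuran. A7 is moisture-sensitive, and its two stereocentres need a separate asymmetric sequence.
- Comparison: mechanistically the cycloaddition cascade is attractive and regiochemically more certain than a C–H insertion. Structurally it leaves the stereochemical problem unsolved, and the step count should be higher than in the chosen plan.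

Key step: step 7

Assumption: Rh2(R-PTTL)4 is written on the assumption that this ligand antipode selects the OCH2 hydrogen leading to 2S; should it lead to 2R, the mirror-image catalyst Rh2(S-PTTL)4 (from L-tert-leucine) is used with no other change.

## Route

Step 1
Reactants: 1 vanillin (4-hydroxy-3-methoxybenzaldehyde)
Product: 2 3-methoxy-4-(triisopropylsilyloxy)benzaldehyde
Conditions: TIPSCl, imidazole, DMF, 0 °C to rt
Reagents that add atoms: chlorotriisopropylsilane, CC(C)[Si](Cl)(C(C)C)C(C)C
Why: Imidazole-promoted O-silylation of a phenol; the triisopropylsilyl ether is chosen because it should survive the Grignard, amine-base and hot basic methanol steps ahead, where smaller aryl silyl ethers are marginal.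

Step 2
Reactants: 2 3-methoxy-4-(triisopropylsilyloxy)benzaldehyde
Product: 3 [3-methoxy-4-(triisopropylsilyloxy)phenyl]methanol
Conditions: NaBH4, THF/MeOH, 0 °C
Reagents that add atoms: none
Why: Borohydride reduction of an aryl aldehyde; low temperature and a short reaction time keep methoxide from attacking the aryl silyl ether.

Step 3
Reactants: 4 4-bromo-2-methoxyphenol
Product: 5 4-bromo-2-iodo-6-methoxyphenol
Conditions: NIS, TsOH·H2O (cat.), MeCN, 0 °C to rt
Reagents that add atoms: N-iodosuccinimide, O=C1CCC(=O)N1I
Why: Electrophilic aromatic iodination; the hydroxyl group is the strongest director and its para position is blocked by bromine, so iodine should enter the single free ortho position.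

Step 4
Reactants: 5 4-bromo-2-iodo-6-methoxyphenol; 3 [3-methoxy-4-(triisopropylsilyloxy)phenyl]methanol
Product: 6 [4-[(4-bromo-2-iodo-6-methoxyphenoxy)methyl]-2-methoxyphenoxy]triisopropylsilane
Conditions: PPh3, DIAD, THF, 0 °C to rt
Reagents that add atoms: none
Why: Mitsunobu etherification of a primary benzylic alcohol with a phenol made acidic by its halogens; it avoids the ionisable 4-silyloxybenzyl halide and the carbonate/DMF conditions that transfer silyl groups from aryl ethers.

Step 5
Reactants: 6 [4-[(4-bromo-2-iodo-6-methoxyphenoxy)methyl]-2-methoxyphenoxy]triisopropylsilane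
Product: 8 methyl 2-[5-bromo-3-methoxy-2-[[3-methoxy-4-(triisopropylsilyloxy)phenyl]methoxy]phenyl]-2-oxoacetate, via arylmagnesium chloride 7 (not isolated)
Conditions: iPrMgCl·LiCl, THF, −30 °C; cannulated into (CO2Me)2 (3 equiv), THF, −78 to −20 °C; aq. NH4Cl
Reagents that add atoms: dimethyl oxalate, COC(=O)C(=O)OC
Why: Iodine–magnesium exchange is far faster at C–I than at C–Br and is helped by the ortho ether oxygen, and an arylmagnesium (unlike an aryllithium) should not deprotonate the benzylic ether; inverse addition to excess oxalate at low temperature stops at the keto ester because the magnesium hemiketal alkoxide persists until work-up.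

Step 6
Reactants: 8 methyl 2-[5-bromo-3-methoxy-2-[[3-methoxy-4-(triisopropylsilyloxy)phenyl]methoxy]phenyl]-2-oxoacetate
Product: 10 methyl 2-[5-bromo-3-methoxy-2-[[3-methoxy-4-(triisopropylsilyloxy)phenyl]methoxy]phenyl]-2-diazoacetate, via tosylhydrazone 9 (not isolated)
Conditions: TsNHNH2, MeOH, 50 °C; solvent switch; DBU, CH2Cl2, 0 °C to rt
Reagents that add atoms: p-toluenesulfonyl hydrazide, Cc1ccc(cc1)S(=O)(=O)NN
Why: Condensation to the N-tosylhydrazone followed by base-induced loss of sulfinate (Bamford–Stevens diazo synthesis) is a standard entry to aryldiazoacetates and needs no sulfonyl azide; methanol matches the methyl ester, so ester exchange is harmless.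

Step 7
Reactants: 10 methyl 2-[5-bromo-3-methoxy-2-[[3-methoxy-4-(triisopropylsilyloxy)phenyl]methoxy]phenyl]-2-diazoacetate
Product: 11 methyl (2S,3R)-5-bromo-7-methoxy-2-[3-methoxy-4-(triisopropylsilyloxy)phenyl]-2,3-dihydro-1-benzofuran-3-carboxylate (cis)
Conditions: Rh2(R-PTTL)4 (1 mol %), toluene, −60 °C, slow addition of 10
Reagents that add atoms: none
Why: Rh2(R-PTTL)4, dirhodium tetrakis[N-phthaloyl-(R)-tert-leucinate], decomposes the aryldiazoacetate with loss of N2 to a donor/acceptor rhodium carbenoid at the future C3, which engages an OCH2 C–H bond in a concerted, asynchronous three-centre transition state with hydride-transfer character. The closest known reaction type is the dirhodium-carboxylate-catalysed enantioselective intramolecular C–H insertion of methyl 2-(2-benzyloxyphenyl)-2-diazoacetates, which gives cis-2-aryl-2,3-dihydrobenzofuran-3-carboxylates. The dihydrofuran ring closes by 1,5-insertion: C3, C3a, C7a, O1 and C2 become the five-membered ring as the C2–C3 bond forms. C2 is set by the catalyst, whose chiral carboxylate ligands distinguish the two enantiotopic hydrogens of the OCH2 group. C3 is set in the same event, and the cis relationship should follow from the approach geometry in which ring B turns away from the ligand wall. Only C2 has to be carried forward, because C3 is corrected in step 8. Site selectivity rests on the substrate: the OCH2 hydrogens are the only ones that are both 1,5-related to the carbene and doubly activated (alpha to oxygen and benzylic to the electron-rich ring B), the methoxy C–H bonds are out of reach or need larger rings, and ylide formation at O1 would need a four-membered ring. Low temperature, a non-coordinating solvent and slow addition should suppress carbene dimerisation and keep the insertion under catalyst control.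

Step 8
Reactants: 11 methyl (2S,3R)-5-bromo-7-methoxy-2-[3-methoxy-4-(triisopropylsilyloxy)phenyl]-2,3-dihydro-1-benzofuran-3-carboxylate (cis)
Product: 12 methyl (2S,3S)-5-bromo-7-methoxy-2-[3-methoxy-4-(triisopropylsilyloxy)phenyl]-2,3-dihydro-1-benzofuran-3-carboxylate (trans)
Conditions: DBU (0.5 equiv), toluene, rt
Reagents that add atoms: none
Why: Thermodynamic epimerisation through the ester enolate; the trans isomer relieves the eclipsing of ring B and the ester, C2 has no acidic hydrogen and stays S, and an amidine base in an aprotic solvent should limit beta-elimination of O1.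

Step 9
Reactants: 12 methyl (2S,3S)-5-bromo-7-methoxy-2-[3-methoxy-4-(triisopropylsilyloxy)phenyl]-2,3-dihydro-1-benzofuran-3-carboxylate (trans)
Product: 13 [(2S,3R)-5-bromo-7-methoxy-2-[3-methoxy-4-(triisopropylsilyloxy)phenyl]-2,3-dihydro-1-benzofuran-3-yl]methanol (trans)
Conditions: LiBH4, THF, 0 °C to rt
Reagents that add atoms: none
Why: LiBH4 reduces the ester to the primary alcohol and leaves the aryl bromide and silyl ether alone; once C3 is no longer alpha to a carbonyl group the trans relationship is locked (the descriptor changes to R only through priorities).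

Step 10
Reactants: 13 [(2S,3R)-5-bromo-7-methoxy-2-[3-methoxy-4-(triisopropylsilyloxy)phenyl]-2,3-dihydro-1-benzofuran-3-yl]methanol (trans)
Product: 14 methyl (2S,3R)-3-(hydroxymethyl)-7-methoxy-2-[3-methoxy-4-(triisopropylsilyloxy)phenyl]-2,3-dihydro-1-benzofuran-5-carboxylate
Conditions: Pd(OAc)2 (3 mol %), Xantphos (6 mol %), CO (1 atm), Et3N, MeOH, 70 °C
Reagents that add atoms: carbon monoxide, [C-]#[O+]; methanol, CO
Why: Palladium-catalysed alkoxycarbonylation of an aryl bromide (oxidative addition to zerovalent palladium, CO insertion, methanolysis of the acylpalladium); the wide-bite-angle ligand allows atmospheric pressure, solvent methanol should outcompete the substrate hydroxyl, and neither stereocentre is acidic any longer.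

Step 11
Reactants: 14 methyl (2S,3R)-3-(hydroxymethyl)-7-methoxy-2-[3-methoxy-4-(triisopropylsilyloxy)phenyl]-2,3-dihydro-1-benzofuran-5-carboxylate
Product: 15 curlignan, methyl (2S,3R)-2-(4-hydroxy-3-methoxyphenyl)-3-(hydroxymethyl)-7-methoxy-2,3-dihydro-1-benzofuran-5-carboxylate
Conditions: TBAF, AcOH (1:1), THF, 0 °C
Reagents that add atoms: none
Why: Fluoride cleavage of the aryl silyl ether; acetic acid keeps the liberated phenol protonated, so O1 should not be expelled through a quinone methide and the methyl ester should not be saponified.

## Compound list

1 | vanillin (4-hydroxy-3-methoxybenzaldehyde) | COc1cc(C=O)ccc1O | starting material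
2 | 3-methoxy-4-(triisopropylsilyloxy)benzaldehyde | COc1cc(C=O)ccc1O[Si](C(C)C)(C(C)C)C(C)C | intermediate
3 | [3-methoxy-4-(triisopropylsilyloxy)phenyl]methanol | COc1cc(CO)ccc1O[Si](C(C)C)(C(C)C)C(C)C | intermediate
4 | 4-bromo-2-methoxyphenol | COc1cc(Br)ccc1O | starting material
5 | 4-bromo-2-iodo-6-methoxyphenol | COc1cc(Br)cc(I)c1O | intermediate
6 | [4-[(4-bromo-2-iodo-6-methoxyphenoxy)methyl]-2-methoxyphenoxy]triisopropylsilane | COc1cc(Br)cc(I)c1OCc1ccc(O[Si](C(C)C)(C(C)C)C(C)C)c(OC)c1 | intermediate
7 | [5-bromo-3-methoxy-2-[[3-methoxy-4-(triisopropylsilyloxy)phenyl]methoxy]phenyl]magnesium chloride | COc1cc(Br)cc([Mg]Cl)c1OCc1ccc(O[Si](C(C)C)(C(C)C)C(C)C)c(OC)c1 | intermediate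
8 | methyl 2-[5-bromo-3-methoxy-2-[[3-methoxy-4-(triisopropylsilyloxy)phenyl]methoxy]phenyl]-2-oxoacetate | COC(=O)C(=O)c1cc(Br)cc(OC)c1OCc1ccc(O[Si](C(C)C)(C(C)C)C(C)C)c(OC)c1 | intermediate
9 | N-tosylhydrazone of 8 | COC(=O)C(=NNS(=O)(=O)c1ccc(C)cc1)c1cc(Br)cc(OC)c1OCc1ccc(O[Si](C(C)C)(C(C)C)C(C)C)c(OC)c1 | intermediate
10 | methyl 2-[5-bromo-3-methoxy-2-[[3-methoxy-4-(triisopropylsilyloxy)phenyl]methoxy]phenyl]-2-diazoacetate | COC(=O)C(=[N+]=[N-])c1cc(Br)cc(OC)c1OCc1ccc(O[Si](C(C)C)(C(C)C)C(C)C)c(OC)c1 | intermediate
11 | methyl (2S,3R)-5-bromo-7-methoxy-2-[3-methoxy-4-(triisopropylsilyloxy)phenyl]-2,3-dihydro-1-benzofuran-3-carboxylate (cis) | Brc1cc(OC)c2c(c1)[C@@H](C(=O)OC)[C@@H](c1ccc(O[Si](C(C)C)(C(C)C)C(C)C)c(OC)c1)O2 | intermediate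
12 | methyl (2S,3S)-5-bromo-7-methoxy-2-[3-methoxy-4-(triisopropylsilyloxy)phenyl]-2,3-dihydro-1-benzofuran-3-carboxylate (trans) | Brc1cc(OC)c2c(c1)[C@H](C(=O)OC)[C@@H](c1ccc(O[Si](C(C)C)(C(C)C)C(C)C)c(OC)c1)O2 | intermediate
13 | [(2S,3R)-5-bromo-7-methoxy-2-[3-methoxy-4-(triisopropylsilyloxy)phenyl]-2,3-dihydro-1-benzofuran-3-yl]methanol (trans) | Brc1cc(OC)c2c(c1)[C@H](CO)[C@@H](c1ccc(O[Si](C(C)C)(C(C)C)C(C)C)c(OC)c1)O2 | intermediate
14 | methyl (2S,3R)-3-(hydroxymethyl)-7-methoxy-2-[3-methoxy-4-(triisopropylsilyloxy)phenyl]-2,3-dihydro-1-benzofuran-5-carboxylate | COC(=O)c1cc(OC)c2c(c1)[C@H](CO)[C@@H](c1ccc(O[Si](C(C)C)(C(C)C)C(C)C)c(OC)c1)O2 | intermediate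
15 | curlignan, methyl (2S,3R)-2-(4-hydroxy-3-methoxyphenyl)-3-(hydroxymethyl)-7-methoxy-2,3-dihydro-1-benzofuran-5-carboxylate | COC(=O)c1cc(OC)c2c(c1)[C@H](CO)[C@@H](c1ccc(O)c(OC)c1)O2 | target

## Step count and risk

Total step count: 11. Longest linear sequence: 10 steps (1 to 2 to 3 to 6 to 8 to 10 to 11 to 12 to 13 to 14 to 15); the branch from 4 joins at step 4.

**Step 7 (key step).** The most likely failure is erosion of enantioselectivity. The strongly donating para-silyloxy group on ring B can push the hydride transfer towards a stepwise, zwitterionic course that the ligands control less well, and the benzyloxy group is twisted out of plane by its two ortho neighbours. Carbene dimerisation is a secondary risk. The fallback replaces catalyst-only control by double stereodifferentiation with a covalently bound auxiliary. It sets out from 8. Mild saponification (LiOH, aqueous THF, 0 °C) should give the keto acid F1. Carbodiimide coupling with (S)-2-hydroxy-1-(pyrrolidin-1-yl)propan-1-one should give the lactamide keto ester F2. Treatment as in step 6 should lead through the tosylhydrazone F3 to the diazo ester F4. Insertion with Rh2(DOSP)4, dirhodium tetrakis[N-(4-dodecylbenzenesulfonyl)prolinate], the auxiliary and the chosen catalyst enantiomer being the matched pair for 2S, should give the trans auxiliary ester F5, if necessary after brief DBU equilibration. LiBH4 then cleaves the auxiliary ester reductively, and the route is rejoined at 13.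

**Step 4.** The Mitsunobu reaction may stall at the doubly ortho-substituted phenol, and the activated benzylic oxyphosphonium ion may ionise and self-condense. The fallback sets out from 3. MsCl and Et3N in CH2Cl2 should convert it into the benzylic chloride F6, which is used at once to O-alkylate 5 with K2CO3 in acetone, a medium that does not strip aryl silyl ethers. The route is rejoined at 6.

**Step 5.** Over-addition of 7 to the keto ester or incomplete and unselective halogen–magnesium exchange would erode the keto ester. The fallback abandons the organomagnesium route. Starting from 6, Pd(PPh3)4, Ag2CO3 and Et3N in toluene at rt should couple the aryl iodide chemoselectively with methyl diazoacetate (handled as a dilute solution). This gives 10 directly and bypasses 7, 8 and 9.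

**Step 8.** Equilibration may be slow with an amidine base, and forcing it invites E1cB opening of the C2–O1 bond to a phenolate and an aryl cinnamate. The fallback moves the epimerisation to the aldehyde oxidation level, where a weak base suffices. Starting from 11, DIBAL-H in toluene at −78 °C should give the cis aldehyde F7. Et3N in CH2Cl2 at 0 °C should equilibrate it to the trans aldehyde F8, and NaBH4 reduction rejoins the route at 13.

**Step 10.** Oxidative addition into the electron-rich aryl bromide may be sluggish, with protodebromination or acylation of the primary hydroxyl group by the acylpalladium as competing processes. The fallback avoids palladium and carbon monoxide. Starting from 13, n-BuLi (2.2 equiv, THF, −78 °C) should form the alkoxide and then the aryllithium, and CO2 should trap it as the carboxylic acid F9. Chemoselective carboxylate alkylation with MeI and KHCO3 in DMF rejoins the route at 14.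

## Further compounds

F1 | step 7 | 2-[5-bromo-3-methoxy-2-[[3-methoxy-4-(triisopropylsilyloxy)phenyl]methoxy]phenyl]-2-oxoacetic acid | OC(=O)C(=O)c1cc(Br)cc(OC)c1OCc1ccc(O[Si](C(C)C)(C(C)C)C(C)C)c(OC)c1
F2 | step 7 | (S)-1-oxo-1-(pyrrolidin-1-yl)propan-2-yl 2-[5-bromo-3-methoxy-2-[[3-methoxy-4-(triisopropylsilyloxy)phenyl]methoxy]phenyl]-2-oxoacetate | C[C@H](OC(=O)C(=O)c1cc(Br)cc(OC)c1OCc1ccc(O[Si](C(C)C)(C(C)C)C(C)C)c(OC)c1)C(=O)N1CCCC1
F3 | step 7 | N-tosylhydrazone of F2 | C[C@H](OC(=O)C(=NNS(=O)(=O)c1ccc(C)cc1)c1cc(Br)cc(OC)c1OCc1ccc(O[Si](C(C)C)(C(C)C)C(C)C)c(OC)c1)C(=O)N1CCCC1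
F4 | step 7 | (S)-1-oxo-1-(pyrrolidin-1-yl)propan-2-yl 2-[5-bromo-3-methoxy-2-[[3-methoxy-4-(triisopropylsilyloxy)phenyl]methoxy]phenyl]-2-diazoacetate | C[C@H](OC(=O)C(=[N+]=[N-])c1cc(Br)cc(OC)c1OCc1ccc(O[Si](C(C)C)(C(C)C)C(C)C)c(OC)c1)C(=O)N1CCCC1
F5 | step 7 | (S)-1-oxo-1-(pyrrolidin-1-yl)propan-2-yl (2S,3S)-5-bromo-7-methoxy-2-[3-methoxy-4-(triisopropylsilyloxy)phenyl]-2,3-dihydro-1-benzofuran-3-carboxylate (trans) | Brc1cc(OC)c2c(c1)[C@H](C(=O)O[C@@H](C)C(=O)N1CCCC1)[C@@H](c1ccc(O[Si](C(C)C)(C(C)C)C(C)C)c(OC)c1)O2
F6 | step 4 | [4-(chloromethyl)-2-methoxyphenoxy]triisopropylsilane | COc1cc(CCl)ccc1O[Si](C(C)C)(C(C)C)C(C)C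
F0 | step 5 | none | none
F7 | step 8 | (2S,3R)-5-bromo-7-methoxy-2-[3-methoxy-4-(triisopropylsilyloxy)phenyl]-2,3-dihydro-1-benzofuran-3-carbaldehyde (cis) | Brc1cc(OC)c2c(c1)[C@@H](C=O)[C@@H](c1ccc(O[Si](C(C)C)(C(C)C)C(C)C)c(OC)c1)O2
F8 | step 8 | (2S,3S)-5-bromo-7-methoxy-2-[3-methoxy-4-(triisopropylsilyloxy)phenyl]-2,3-dihydro-1-benzofuran-3-carbaldehyde (trans) | Brc1cc(OC)c2c(c1)[C@H](C=O)[C@@H](c1ccc(O[Si](C(C)C)(C(C)C)C(C)C)c(OC)c1)O2
F9 | step 10 | (2S,3R)-3-(hydroxymethyl)-7-methoxy-2-[3-methoxy-4-(triisopropylsilyloxy)phenyl]-2,3-dihydro-1-benzofuran-5-carboxylic acid | OC(=O)c1cc(OC)c2c(c1)[C@H](CO)[C@@H](c1ccc(O[Si](C(C)C)(C(C)C)C(C)C)c(OC)c1)O2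
A1 | alternative 1 | methyl 5-[1-(tert-butyldimethylsilyloxy)-3-ethynyloxy-3-(3-methoxy-4-methoxymethoxyphenyl)propan-2-yl]furan-3-carboxylate, both centres as in the target | COC(=O)c1coc(c1)[C@H](CO[Si](C)(C)C(C)(C)C)[C@@H](c1ccc(OCOC)c(OC)c1)OC#C
A2 | alternative 1 | methyl trans-3-(tert-butyldimethylsilyloxymethyl)-7-hydroxy-2-(3-methoxy-4-methoxymethoxyphenyl)-2,3-dihydro-1-benzofuran-5-carboxylate | COC(=O)c1cc(O)c2c(c1)[C@H](CO[Si](C)(C)C(C)(C)C)[C@@H](c1ccc(OCOC)c(OC)c1)O2
A3 | alternative 2 | methyl 3-[1-(tert-butyldimethylsilyloxy)-3-(4-hydroxy-3-methoxyphenyl)propan-2-yl]-4-hydroxy-5-methoxybenzoate, C3 as in the target | COC(=O)c1cc(OC)c(O)c(c1)[C@H](CO[Si](C)(C)C(C)(C)C)Cc1ccc(O)c(OC)c1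
A4 | alternative 2 | para-quinone methide of A3 | COC(=O)c1cc(OC)c(O)c(c1)[C@H](CO[Si](C)(C)C(C)(C)C)C=C1C=CC(=O)C(OC)=C1
A5 | alternative 2 | curlignan primary tert-butyldimethylsilyl ether | COC(=O)c1cc(OC)c2c(c1)[C@H](CO[Si](C)(C)C(C)(C)C)[C@@H](c1ccc(O)c(OC)c1)O2
A6 | alternative 3 | methyl 3-bromo-2-oxo-2H-pyran-5-carboxylate | COC(=O)C1=COC(=O)C(Br)=C1
A7 | alternative 3 | trans-4-(tert-butyldimethylsilyloxymethyl)-5-(3-methoxy-4-methoxymethoxyphenyl)-2-(trimethylsilyloxy)-4,5-dihydrofuran | C[Si](C)(C)OC1=C[C@H](CO[Si](C)(C)C(C)(C)C)[C@@H](c2ccc(OCOC)c(OC)c2)O1
A8 | alternative 3 | methyl trans-7-bromo-3-(tert-butyldimethylsilyloxymethyl)-2-(3-methoxy-4-methoxymethoxyphenyl)-2,3-dihydro-1-benzofuran-5-carboxylate | COC(=O)c1cc(Br)c2c(c1)[C@H](CO[Si](C)(C)C(C)(C)C)[C@@H](c1ccc(OCOC)c(OC)c1)O2
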